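**Plan**

- Enabling feature: the central benzene ring carries C–OH, C–H and C–OMe on three neighbouring carbons and three sp3 arms (4-hydroxybenzyl, 2-phenylethyl, 4-hydroxybenzyl) on the other three. This is the imprint of a vinylketene (the C–OH carbon plus the three arm-bearing carbons) joined to methoxyacetylene (the CH and the C–OMe).
- Retrosynthesis: with both outer phenols masked as benzyl ethers, the ring bonds C(OH)–CH, C(OMe)–C(benzyl) and C(OH)–C(benzyl) are cut, giving a 2,3,4-trisubstituted cyclobutenone and methoxyacetylene. The phenethyl–ring bond is cut next (Grignard addition with carbonyl transposition). The four-membered ring is then cut into an aldoketene and a benzylated ethyl ynol ether, and finally the propargylic C–C bond is cut.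
- Forward: acetylide alkylation, ketene–ynol ether (2+2) cycloaddition (four-membered ring), phenethyl introduction, benzannulation that expands the four-membered ring by two carbons into the central arene, hydrogenolysis. The three outer benzene rings are bought.
- Stereochemistry: the target has no stereocentre. The single sp3 ring carbon of the cyclobutenones is racemic and disappears on aromatisation.

Key step: step 6

Assumption: methoxyacetylene is taken not to be a stock chemical and is made and used as a cold toluene solution; ethoxyacetylene is used as its commercial hexane solution.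

**Route**

Step 1
Reactants: 1 ethoxyacetylene; 2 4-(benzyloxy)benzyl bromide
Product: 4 1-(benzyloxy)-4-(3-ethoxyprop-2-yn-1-yl)benzene, via lithium ethoxyethynide 3 (not isolated)
Conditions: n-BuLi, THF, −78 °C; then 2, DMPU, −78 °C to rt
Reagents that add atoms: none
Why: Deprotonation of the terminal ynol ether gives acetylide 3, which should displace the reactive benzylic bromide in an SN2 acetylide alkylation accelerated by the dipolar cosolvent; a slight excess of acetylide over bromide keeps free base away from the product.

Step 2
Reactants: 5 3-[4-(benzyloxy)phenyl]propanoic acid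
Product: 6 3-[4-(benzyloxy)phenyl]propanoyl chloride
Conditions: (COCl)2, cat. DMF, CH2Cl2, 0 °C to rt; concentrate and use crude
Reagents that add atoms: oxalyl chloride, ClC(=O)C(=O)Cl
Why: Standard acid chloride formation through the chloroiminium species generated from DMF and oxalyl chloride; the aryl benzyl ether is inert to these conditions.

Step 3
Reactants: 4 1-(benzyloxy)-4-(3-ethoxyprop-2-yn-1-yl)benzene; 6 3-[4-(benzyloxy)phenyl]propanoyl chloride
Product: 8 2,4-bis[4-(benzyloxy)benzyl]-3-ethoxycyclobut-2-en-1-one (racemic), via [4-(benzyloxy)benzyl]ketene 7 (not isolated)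
Conditions: Et3N, CH2Cl2, slow addition of 6 to 4, rt to 40 °C
Reagents that add atoms: none
Why: Dehydrochlorination of 6 by the amine releases aldoketene 7 at low stationary concentration, and the electron-rich ynol ether should trap it in a ketene–alkyne (2+2) cycloaddition in which the nucleophilic benzyl-bearing alkyne carbon bonds to the ketene carbonyl carbon, giving the 3-ethoxycyclobutenone with its C4 stereocentre racemic.

Step 4
Reactants: 8 2,4-bis[4-(benzyloxy)benzyl]-3-ethoxycyclobut-2-en-1-one; 9 2-phenylethylmagnesium chloride
Product: 11 2,4-bis[4-(benzyloxy)benzyl]-3-(2-phenylethyl)cyclobut-2-en-1-one (racemic), via cyclobutenol 10 (not isolated)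
Conditions: 9, THF, −78 to 0 °C; then 1 M aq HCl, 0 °C to rt
Reagents that add atoms: water, O
Why: 1,2-Addition of the Grignard reagent to the vinylogous ester carbonyl gives carbinol 10 (enolisation is disfavoured because the enolate would be a cyclobutadiene), and dilute acid then hydrolyses the enol ether and eliminates water in a Stork–Danheiser transposition that moves the carbonyl to the former C3 and leaves phenethyl on the β-carbon; the C4 centre stays racemic.

Step 5
Reactants: 12 chloroacetaldehyde dimethyl acetal (2-chloro-1,1-dimethoxyethane)
Product: 14 methoxyacetylene (methoxyethyne; cold toluene solution), via sodium methoxyethynide 13 (not isolated)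
Conditions: NaNH2 (3 equiv), liq. NH3, −33 °C; evaporate NH3; cold brine, −20 °C; distil into toluene at −40 °C
Reagents that add atoms: none
Why: Twofold base-induced elimination (methanol, then hydrogen chloride) from the chloroacetal gives sodium acetylide 13, and cold aqueous protonation liberates the volatile ynol ether, which is the standard alkoxyacetylene preparation.

Step 6
Reactants: 11 2,4-bis[4-(benzyloxy)benzyl]-3-(2-phenylethyl)cyclobut-2-en-1-one; 14 methoxyacetylene
Product: 19 2,4-bis[4-(benzyloxy)benzyl]-5-methoxy-3-(2-phenylethyl)phenol, via vinylketene 15 (not isolated), via 4-alkenylcyclobutenone 16 (not isolated), via dienylketene 17 (not isolated), via cyclohexa-2,4-dienone 18 (not isolated)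
Conditions: 14 (excess), toluene, sealed tube, 80 °C then 110 °C; then KOH, MeOH, rt (cleaves any aryl ester by-product)
Reagents that add atoms: none
Why: Heating should open 11 by four-electron conrotatory electrocyclic cleavage of the C1–C4 bond, the C4 benzyl arm rotating outward, to give vinylketene 15, which methoxyacetylene intercepts in a regioselective ketene–alkyne (2+2) cycloaddition to 16; a second four-electron opening gives dienylketene 17, six-electron electrocyclisation joins the ketene carbon to the terminal alkene carbon to give dienone 18, and enolisation gives the phenol. This is the thermal Danheiser benzannulation of a cyclobutenone with an alkoxyacetylene, the established route to resorcinol monoethers. The only ring that persists is the central benzene ring, closed by disrotatory 6π electrocyclisation in a net (4+2) sense after a transient four-membered ring: the former carbonyl carbon becomes C–OH, the alkyne supplies the lone CH and the C–OMe, and cyclobutenone C2, C3 and C4 deliver benzyl, phenethyl and benzyl in order. No stereocentre is created that survives, because the racemic sp3 carbon of 11, 16 and 18 ends as an aromatic carbon. The one selectivity required is the orientation of the (2+2) step, which is secured by the polarisation of the ynol ether: its nucleophilic terminal CH carbon attacks the electrophilic ketene carbonyl carbon, so H ends between OH and OMe. The methyl ynol ether cannot fragment by retro-ene reaction at these temperatures, and the benzyl ethers and sp3 arms are inert to neutral heating.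

Step 7
Reactants: 19 2,4-bis[4-(benzyloxy)benzyl]-5-methoxy-3-(2-phenylethyl)phenol
Product: 20 IN1158: 2,4-bis(4-hydroxybenzyl)-5-methoxy-3-(2-phenylethyl)phenol
Conditions: H2 (1 atm), 10% Pd/C, EtOAc/MeOH, rt
Reagents that add atoms: none
Why: Heterogeneous hydrogenolysis should cleave the two benzylic C–O bonds of the aryl benzyl ethers, while the aryl methyl ether, the diarylmethane C–C bonds and the arene rings are untouched at ambient pressure.

**Compound list**

1 | ethoxyacetylene (ethoxyethyne) | CCOC#C | starting material
2 | 4-(benzyloxy)benzyl bromide | BrCc1ccc(OCc2ccccc2)cc1 | starting material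
3 | lithium ethoxyethynide (in situ) | [Li]C#COCC | intermediate
4 | 1-(benzyloxy)-4-(3-ethoxyprop-2-yn-1-yl)benzene | CCOC#CCc1ccc(OCc2ccccc2)cc1 | intermediate
5 | 3-[4-(benzyloxy)phenyl]propanoic acid | OC(=O)CCc1ccc(OCc2ccccc2)cc1 | starting material
6 | 3-[4-(benzyloxy)phenyl]propanoyl chloride | ClC(=O)CCc1ccc(OCc2ccccc2)cc1 | intermediate
7 | [4-(benzyloxy)benzyl]ketene, 3-[4-(benzyloxy)phenyl]prop-1-en-1-one (in situ) | O=C=CCc1ccc(OCc2ccccc2)cc1 | intermediate
8 | 2,4-bis[4-(benzyloxy)benzyl]-3-ethoxycyclobut-2-en-1-one (racemic at C4) | CCOC1=C(Cc2ccc(OCc3ccccc3)cc2)C(=O)C1Cc1ccc(OCc2ccccc2)cc1 | intermediate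
9 | 2-phenylethylmagnesium chloride (THF solution) | Cl[Mg]CCc1ccccc1 | starting material
10 | 2,4-bis[4-(benzyloxy)benzyl]-3-ethoxy-1-(2-phenylethyl)cyclobut-2-en-1-ol (racemic diastereomer mixture, in situ) | CCOC1=C(Cc2ccc(OCc3ccccc3)cc2)C(O)(CCc2ccccc2)C1Cc1ccc(OCc2ccccc2)cc1 | intermediate
11 | 2,4-bis[4-(benzyloxy)benzyl]-3-(2-phenylethyl)cyclobut-2-en-1-one (racemic at C4) | O=C1C(Cc2ccc(OCc3ccccc3)cc2)=C(CCc2ccccc2)C1Cc1ccc(OCc2ccccc2)cc1 | intermediate
12 | chloroacetaldehyde dimethyl acetal (2-chloro-1,1-dimethoxyethane) | COC(CCl)OC | starting material
13 | sodium methoxyethynide (in situ) | [Na]C#COC | intermediate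
14 | methoxyacetylene (methoxyethyne) | COC#C | intermediate
15 | (3E)-2-[4-(benzyloxy)benzyl]-5-[4-(benzyloxy)phenyl]-3-(2-phenylethyl)penta-1,3-dien-1-one (vinylketene, in situ) | O=C=C(Cc1ccc(OCc2ccccc2)cc1)/C(CCc1ccccc1)=C/Cc1ccc(OCc2ccccc2)cc1 | intermediate
16 | 4-[4-(benzyloxy)benzyl]-4-[(2E)-1-[4-(benzyloxy)phenyl]-5-phenylpent-2-en-3-yl]-3-methoxycyclobut-2-en-1-one (racemic, in situ) | O=C1C=C(OC)C1(Cc1ccc(OCc2ccccc2)cc1)/C(CCc1ccccc1)=C/Cc1ccc(OCc2ccccc2)cc1 | intermediate
17 | (3E,5E)-4-[4-(benzyloxy)benzyl]-7-[4-(benzyloxy)phenyl]-3-methoxy-5-(2-phenylethyl)hepta-1,3,5-trien-1-one (dienylketene, in situ) | O=C=C/C(OC)=C(Cc1ccc(OCc2ccccc2)cc1)\C(CCc1ccccc1)=C\Cc1ccc(OCc2ccccc2)cc1 | intermediate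
18 | 4,6-bis[4-(benzyloxy)benzyl]-3-methoxy-5-(2-phenylethyl)cyclohexa-2,4-dien-1-one (racemic at C6, in situ) | O=C1C=C(OC)C(Cc2ccc(OCc3ccccc3)cc2)=C(CCc2ccccc2)C1Cc1ccc(OCc2ccccc2)cc1 | intermediate
19 | 2,4-bis[4-(benzyloxy)benzyl]-5-methoxy-3-(2-phenylethyl)phenol | COc1cc(O)c(Cc2ccc(OCc3ccccc3)cc2)c(CCc2ccccc2)c1Cc1ccc(OCc2ccccc2)cc1 | intermediate
20 | IN1158, 2,4-bis(4-hydroxybenzyl)-5-methoxy-3-(2-phenylethyl)phenol | COc1cc(O)c(Cc2ccc(O)cc2)c(CCc2ccccc2)c1Cc1ccc(O)cc1 | target

**Summary**

Total step count: 7.
Longest linear sequence: 5 steps (steps 1, 3, 4, 6, 7; the branch through steps 2, 3, 4, 6, 7 is equally long).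

Steps most likely to fail:

1. Step 6. The low-boiling alkyne may escape into the headspace or oligomerise on heating. The vinylketene would then go untrapped and instead dimerise or acylate the phenol already formed. The fallback sets out from cyclobutenone 11 and methoxyacetylene 14 and comes back at phenol 19. Compound 14 is lithiated (n-BuLi, THF, −78 °C) and silylated with Me3SiCl to give the distillable, far less volatile 1-methoxy-2-(trimethylsilyl)ethyne F1. Benzannulation of 11 with F1 under the same thermal regime should give 2,4-bis[4-(benzyloxy)benzyl]-5-methoxy-3-(2-phenylethyl)-6-(trimethylsilyl)phenol F2 with the same orientation, since the silyl-bearing alkyne carbon remains the nucleophilic one. Ipso-protodesilylation of this electron-rich arylsilane with CF3CO2H in CH2Cl2 at 0 °C then returns 19.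

2. Step 3. The aldoketene may dimerise to its β-lactone dimer faster than the ynol ether captures it, and amine hydrochloride may degrade the acid-sensitive ynol ether. The fallback sets out from ynol ether 4 alone and comes back at cyclobutenone 8. Heating 4 in toluene at about 110 to 120 °C should trigger retro-ene loss of ethylene from the ethyl ynol ether. This generates the same ketene 7 slowly, without amine and in a large excess of its trap, so that (2+2) capture by a second molecule of 4 leads directly to 8. Acid 5 and chloride 6 are then not needed, and no compound outside the list arises (F0).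

3. Step 1. The basic acetylide may isomerise the doubly activated propargylic–benzylic CH2 of the product to the allenyl ether, or halogen–metal exchange may lead to homocoupling of the benzylic bromide. The fallback sets out from lithium acetylide 3 and bromide 2 and comes back at ynol ether 4. Transmetalation of 3 with ZnCl2 in THF gives the much less basic (ethoxyethynyl)zinc chloride F3. Negishi sp–sp3 coupling of F3 with 2, catalysed by Pd(PPh3)4 in THF at rt, should then form the same C–C bond under essentially non-basic conditions.

**Further compounds**

F1 | step 6 | 1-methoxy-2-(trimethylsilyl)ethyne | COC#C[Si](C)(C)C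
F2 | step 6 | 2,4-bis[4-(benzyloxy)benzyl]-5-methoxy-3-(2-phenylethyl)-6-(trimethylsilyl)phenol | COc1c([Si](C)(C)C)c(O)c(Cc2ccc(OCc3ccccc3)cc2)c(CCc2ccccc2)c1Cc1ccc(OCc2ccccc2)cc1
F0 | step 3 | none | none
F3 | step 1 | (ethoxyethynyl)zinc chloride | CCOC#C[Zn]Cl
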